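**Assumption:** the 3‑benzoyl‑2,4,9‑trione is taken in the enol form drawn for the target; its enol tautomers interconvert, so the last step delivers this compound.

**Locants used throughout:** C1 is the bridgehead next to the CMe2 carbon C8; C2–C3–C4 is the oxygenated three‑carbon bridge (C3 benzoylated); C5 is the second bridgehead; C6 is the ring CH2; C7 is the prenyl‑bearing CH; C9 is the bridging carbonyl. Ring A = C1, C2, C3, C4, C5, C9; ring B = C1, C8, C7, C6, C5, C9. "Prenyl" = 3‑methylbut‑2‑en‑1‑yl.

## Analysis of the target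

Compound 19 is a bicyclo[3.3.1]nonane‑2,4,9‑trione: ring A is a 2‑acylcyclohexane‑1,3‑dione held as an enol, ring B is a cyclohexanone, and the rings share C1, C9 and C5. It has three stereocentres: the quaternary bridgeheads C1 and C5, each prenylated, and the tertiary C7, also prenylated. C1 and C5 are tied to each other by the bridge, so only the absolute sense and the relation of C7 to the bridge are free. Here the C7 prenyl lies on the same face of ring B as C2–C4 (the endo, 7‑epi‑clusianone‑type arrangement; 1S,5R,7S in the drawn tautomer). The three trisubstituted alkenes exclude strong acid, electrophilic oxidants, heterogeneous hydrogenation and hydroboration. The acidic β‑triketone is open to retro‑Claisen cleavage and is best carried as a methyl enol ether to the last step. The difficulty is congestion: C1, C8 and C5 are quaternary, C1 and C8 are adjacent, and both bridgeheads sit between carbonyl groups; the endo C7 centre is the epimer that acylative annulation of a preformed ring B does not favour. The plan rests on one feature: C5–C9 and C1–C2 are both acyl–α‑carbon bonds, and cutting them opens both rings to a single chain C2–C3–C4–C5–C6–C7–C8–C1–C9 in which only C7 is a fixed stereocentre.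

## Retrosynthetic reasoning

**19 ⇒ 18 ⇒ 16 + 17.** The enol is traced back to methyl ether 18 (O–CH3 bond), and the C3–benzoyl bond is cut to give vinylogous ester 16 and benzoyl chloride 17. C3 is the only carbon of 16 that can be metalated, because both bridgeheads are quaternary, so the benzoyl group stays out of all earlier base chemistry. Forward, C3 must be lithiated and acylated, and the ether cleaved without acid.

**16 ⇒ 14 (through 15).** C1–C2 and C5–C9 are cut. Both are Claisen retrons, and no other pair of cuts opens both rings while leaving a chain with a single stereocentre. The gain is two rings, two quaternary centres and two stereocentres in one operation. Forward, C5 (γ to the ester of the 3‑methoxy enoate) must acylate at C9 to close ring B as cyclohexanone 15; then C1, now α to a ketone, must acylate at C2 to close ring A. The C4 enol ether makes C5–H acidic and removes the C3 proton that would otherwise turn the C2 ester into an unreactive enolate.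

**14 ⇒ 13 ⇒ 12 + 3.** The O‑methyl bond of 14 is cut to β‑keto ester 13, and the C5–prenyl bond of 13 to keto ester 12 and prenyl bromide 3. C5 is the γ‑carbon of a β‑keto ester, where a dianion reacts cleanly with an allylic halide; its configuration is irrelevant because C5 becomes trigonal in the key step.

**12 ⇒ 10 + 11.** The C5–C6 bond is cut to iodide 10 and methyl acetoacetate 11. This supplies C2–C5 from a commodity reagent by a second γ‑alkylation, with C6 as the electrophile so that the C7 centre is never adjacent to an enolisable carbonyl.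

**10 ⇒ 9 ⇒ 8 ⇒ 7 + 3.** The iodide comes from alcohol 9 and that from imide 8, whose C7–prenyl bond is cut to imide 7 and 3. This is the only stereo‑defining step before the key step: C7 is α to the C6 carbonyl, so an auxiliary‑controlled enolate alkylation sets it, and reduction then converts C6 into the CH2 of the target.

**7 ⇒ 4 + 5 (via 6); 4 ⇒ 2 + 3; 2 ⇒ 1.** The C6–N bond is cut to acid 4 and auxiliary 5, the C1–prenyl bond of 4 to half ester 2 and 3, and 2 to anhydride 1. The unit C6–C7–C8(Me2)–C1–C9 is 3,3‑dimethylglutaric acid, so the quaternary carbon and both arms are bought and never have to be made. Opening 1 differentiates the arms as ester (C9) and acid (C6).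

## Alternatives that were turned down

**Alternative 1:** Ring B is disconnected at C5–C6 and C7–C8 into 4‑methyl‑2‑(triisopropylsilyloxy)penta‑1,3‑diene A2 and 3‑acryloyl‑1,3‑oxazolidin‑2‑one A3. Forward, Cu(OTf)2 (divalent copper) with a C2‑symmetric bis(oxazoline) would catalyse the [4+2] cycloaddition to ring B silyl enol ether A1, setting C7.
- For: the stereocentre comes from a catalyst, not a stoichiometric auxiliary, and ring B, the gem‑dimethyl carbon and a regiodefined enol ether arrive in one step. On catalytic enantiocontrol and on precedent for the reaction type it is stronger than the chosen plan.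
- Against: A2 has two methyl groups on its reacting terminus, one necessarily inside the s‑cis conformer, and the new C7–C8 bond joins a fully substituted carbon to the acyl‑bearing carbon. The concerted path is therefore slow, and an open‑chain Mukaiyama–Michael adduct at C5 is the likely diversion.
- After A1, the acyl carbon on C7 must be turned into a prenyl group (one carbon short), C1 and C5 must each be prenylated, and ring A must be built by bridging C1 and C5. A bridge introduced by acylating a preformed ring B enters axially with the C7 substituent equatorial, which is the exo relation, opposite to what 19 needs.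
- Comparison: the chosen plan gives up catalysis, but C7 is prenylated before any ring exists, both rings and both quaternary bridgeheads form in one operation, and the endo relation follows from the first closure.

**Alternative 2:** Ring B is opened at C5–C6. The precursor is the dearomatised acylphloroglucinol A5 (ring A complete, benzoyl at C3, prenyl at C1 and C5, a CMe2–C(=O)CH3 chain on C1). Forward, the polyanion made with LiN(iPr)2 is oxidised with Fe(acac)3 (trivalent iron) so that the methyl ketone carbon C6 couples with the ring enolate carbon C5, giving the 7‑oxo compound A4.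
- For: A5 is a few alkylations from a cheap acylphloroglucinol, the benzoyl group and the ring A oxidation pattern are present from the start, and the hindered C5–C6 bond is made by a coupling that tolerates congestion. In convergence and step count up to its key product it is stronger than the chosen plan.
- Against: C5 of A5 belongs to a strongly stabilised triketonate that is hard to oxidise, so homocoupling of the ketone enolate or reaction at oxygen competes. The absolute configuration must come from an enantioselective dearomative alkylation at C1. Above all, A4 lacks the one stereocentre that defines this target.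
- Turning the neopentyl C7 ketone into a prenyl‑bearing CH needs olefination or allylation and then a reduction that tells four alkenes apart. Hydrogen delivery from the open exo face would in principle give the endo prenyl, so on the sense of C7 control the alternative is no worse, but the chemoselectivity is unsolved.
- Comparison: the chosen plan fixes C7 first by auxiliary alkylation and lets it direct C5 and C1, at the price of a longer linear sequence.

**Alternative 3:** The C1–C8 bond is traced back to a 1,2‑shift. The precursor is the cis‑fused hydrindanone A7, in which C8 is still bonded to the carbinol carbon C9 and C1 is the CH2 next to the enol ether carbon. Forward, deprotonation and reaction with PhI(OAc)2 (trivalent iodine) place the iodine group on C1; C8 migrates from C9 to C1 as iodobenzene leaves, C9 becomes the bridging ketone and the cyclopentane grows into ring B, giving A6.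
- For: the step is irreversible, so it is stronger than the chosen plan on driving force; the migration is stereospecific; C5 and C7 can be set beforehand on a compact bicycle.
- Against: A6 has hydrogen at C1, and the missing prenyl would have to go onto the bridgehead next to the gem‑dimethyl carbon, the most hindered position of the skeleton. A7, with a quaternary carbon, a tertiary carbinol and the C7 centre, needs its own multistep stereocontrolled synthesis. Iodination may occur at C3, C5 may migrate instead of C8, acetate may simply substitute, and the oxidant can attack the prenyl alkenes.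
- Comparison: the chosen plan is weaker in driving force, since its two acylations are in principle reversible, but it delivers both bridgeheads fully substituted and needs only two steps after the key step.

Key step: step 10

## Route

**Step 1**
Reactants: 1 3,3‑dimethylglutaric anhydride
Product: 2 5‑methoxy‑3,3‑dimethyl‑5‑oxopentanoic acid
Conditions: MeOH, reflux
Reagents that add atoms: methanol, CO
Why: Alcoholysis of a symmetrical cyclic anhydride; either carbonyl gives the same half ester, which marks the two arms of the quaternary unit as C9 (ester) and C6 (acid).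

**Step 2**
Reactants: 2 5‑methoxy‑3,3‑dimethyl‑5‑oxopentanoic acid; 3 prenyl bromide (1‑bromo‑3‑methylbut‑2‑ene)
Product: 4 rac‑4‑(methoxycarbonyl)‑3,3,7‑trimethyloct‑6‑enoic acid
Conditions: LiN(iPr)2 (2.2 equiv), THF, −78 to −20 °C; 3, −78 °C to rt; dilute HCl
Reagents that add atoms: none
Why: Alkylation of a carboxylate/ester‑enolate dianion: after the acid is deprotonated, the second equivalent of base removes the proton α to the ester, far more acidic than that α to the carboxylate, so prenylation occurs at the future C1; its configuration is irrelevant because C1 is enolised in step 10.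

**Step 3**
Reactants: 4 rac‑4‑(methoxycarbonyl)‑3,3,7‑trimethyloct‑6‑enoic acid; 5 (R)‑4‑benzyl‑1,3‑oxazolidin‑2‑one
Product: 7 methyl 5‑[(4R)‑4‑benzyl‑2‑oxo‑1,3‑oxazolidin‑3‑yl]‑3,3‑dimethyl‑2‑(3‑methylbut‑2‑en‑1‑yl)‑5‑oxopentanoate (both C2 epimers), via mixed pivalic anhydride 6 (not isolated)
Conditions: tBuCOCl, Et3N, THF, −20 °C; then 5, LiCl, −20 °C to rt
Reagents that add atoms: none
Why: N‑Acylation of the Evans auxiliary through a mixed anhydride; the oxazolidinone attacks the CH2–C(=O) carbonyl and not the tert‑alkyl pivaloyl one, and the hindered methyl ester is untouched.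

**Step 4**
Reactants: 7 imide (both C2 epimers); 3 prenyl bromide
Product: 8 methyl (4R)‑5‑[(4R)‑4‑benzyl‑2‑oxo‑1,3‑oxazolidin‑3‑yl]‑3,3‑dimethyl‑2,4‑bis(3‑methylbut‑2‑en‑1‑yl)‑5‑oxopentanoate (both C2 epimers)
Conditions: NaN(SiMe3)2 (1.1 equiv), THF, −78 °C; 3 (3 equiv), −78 to −30 °C
Reagents that add atoms: none
Why: Evans asymmetric alkylation: one equivalent of base removes only the imide α‑proton, and the chelated (Z)‑sodium enolate is alkylated on the face away from the benzyl group, which with the (R)‑auxiliary gives the C7 configuration of the target; prenyl bromide is reactive enough for this neopentyl‑type enolate.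

**Step 5**
Reactants: 8 C7‑prenylated imide
Product: 9 methyl (4R)‑4‑(hydroxymethyl)‑3,3,7‑trimethyl‑2‑(3‑methylbut‑2‑en‑1‑yl)oct‑6‑enoate (both C2 epimers)
Conditions: LiBH4, MeOH (1 equiv), Et2O, 0 °C; cold pH 7 buffer
Reagents that add atoms: none
Why: Reductive removal of the auxiliary: the imide carbonyl is far more electrophilic than the α‑branched neopentyl methyl ester, which should survive; cold neutral work‑up and immediate use keep the δ‑hydroxy ester from closing to the lactone, and 5 is recovered.

**Step 6**
Reactants: 9 hydroxy ester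
Product: 10 methyl (4R)‑4‑(iodomethyl)‑3,3,7‑trimethyl‑2‑(3‑methylbut‑2‑en‑1‑yl)oct‑6‑enoate (both C2 epimers)
Conditions: I2, PPh3, imidazole, CH2Cl2, 0 °C to rt
Reagents that add atoms: iodine, II
Why: Appel‑type iodination of a primary alcohol through its alkoxyphosphonium salt under nearly neutral conditions that leave the prenyl alkenes and the ester alone; C7 is not involved.

**Step 7**
Reactants: 10 iodo ester; 11 methyl acetoacetate
Product: 12 dimethyl (4R)‑3,3‑dimethyl‑2,4‑bis(3‑methylbut‑2‑en‑1‑yl)‑7‑oxononanedioate (both C2 epimers)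
Conditions: 11 (3 equiv), NaH then n‑butyllithium, THF, 0 °C; 10, DMPU, 0 °C to rt
Reagents that add atoms: none
Why: γ‑Alkylation of a β‑keto ester dianion: the terminal carbanion is the more nucleophilic site and displaces the primary iodide (SN2), forming C5–C6; excess dianion compensates for the β‑branching of 10.

**Step 8**
Reactants: 12 keto diester; 3 prenyl bromide
Product: 13 dimethyl (4S)‑3,3‑dimethyl‑2,4,6‑tris(3‑methylbut‑2‑en‑1‑yl)‑7‑oxononanedioate (C2 and C6 epimers)
Conditions: LiN(iPr)2 (2.1 equiv), THF, −78 to 0 °C; 3, −78 to 0 °C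
Reagents that add atoms: none
Why: Second γ‑alkylation of a β‑keto ester dianion, now with a reactive allylic bromide at the C5 methylene; the base is held at two equivalents so that the hindered C1–H is not removed, and the C7 descriptor changes only because the priorities change.

**Step 9**
Reactants: 13 triprenyl keto diester
Product: 14 dimethyl (2E,6S)‑3‑methoxy‑7,7‑dimethyl‑4,6,8‑tris(3‑methylbut‑2‑en‑1‑yl)non‑2‑enedioate (C4 and C8 epimers)
Conditions: HC(OMe)3, MeOH, TsOH·H2O (5 mol%), rt to 40 °C; Et3N
Reagents that add atoms: trimethyl orthoformate, COC(OC)OC; methanol, CO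
Why: Acid‑catalysed O‑methylation of the β‑keto ester, the orthoformate acting as methanol source and water scavenger; under equilibrating conditions the (E)‑3‑methoxy enoate is the expected major isomer, and a mild sulfonic acid at low loading should spare the prenyl groups.

**Step 10**
Reactants: 14 (E)‑3‑methoxy enoate diester
Product: 16 (1R,5S,7S)‑4‑methoxy‑8,8‑dimethyl‑1,5,7‑tris(3‑methylbut‑2‑en‑1‑yl)bicyclo[3.3.1]non‑3‑ene‑2,9‑dione, via cyclohexanone keto enoate 15 (not isolated)
Conditions: LiN(iPr)2 (1.1 equiv), THF, −78 to −20 °C; LiN(iPr)2 (1.3 equiv), −78 °C to rt; aq. NH4Cl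
Reagents that add atoms: none
Why: Proposed new method: LiN(iPr)2 removes the γ‑proton at C5 of the 3‑methoxy enoate, the γ‑carbon of the dienolate adds to the C9 ester and methoxide leaves to give cyclohexanone 15, whose C1–H, now α to a ketone, is removed by the second charge of base so that C1 adds to the C2 ester and a second methoxide leaves. The closest known reaction types are the γ‑acylation of β‑alkoxy enoate dienolates and β‑keto ester dianions by esters and the Dieckmann condensation; their union into a bridged bicycle in one flask is without precedent. Ring B closes 6‑(enolexo)‑exo‑trig and ring A 6‑(enolendo)‑exo‑trig, both favourable modes. C5 is set in the first closure: in a chair with the C7 prenyl equatorial, allylic 1,3‑strain between the substituents of C4 and the C6–C7 bond keeps the planar C4 arm anti to C7 (pseudo‑equatorial), so C9 bonds to the face that leaves C4 cis to the C7 prenyl. C1 is set by constraint, because the three‑atom bridge can span C1 and C5 on one face only, and both C1 epimers of 14 converge through the enolate. The first closure is pulled forward by enolisation of 15; the second has no such sink and relies on LiOMe being a poor nucleophile in THF and on the shielding of C9 by two quaternary carbons against retro‑Claisen cleavage. The step needs γ‑deprotonation at C5 before the neopentyl C1–H (hence the staged base), C‑ over O‑acylation of the C1 enolate (the enol lactone would be reopened by methoxide), and a C3=C4 geometry with C2 syn to C5; because the dienolate erases the geometry of 14, 15 may form as either alkene isomer, and interconversion by reversible addition of LiOMe at C4 is counted on to feed the isomer that can close.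

**Step 11**
Reactants: 16 bicyclic vinylogous ester; 17 benzoyl chloride
Product: 18 (1S,5S,7S)‑3‑benzoyl‑4‑methoxy‑8,8‑dimethyl‑1,5,7‑tris(3‑methylbut‑2‑en‑1‑yl)bicyclo[3.3.1]non‑3‑ene‑2,9‑dione
Conditions: lithium 2,2,6,6‑tetramethylpiperidide (1.5 equiv), THF, −78 °C; 17, −78 °C
Reagents that add atoms: none
Why: Vinylic lithiation at C3 of the vinylogous ester (flanked by the C2 carbonyl and the C4 methoxy group, with no enolisable proton in the molecule) followed by C‑acylation; this metalation–acylation is established for bicyclic vinylogous esters of this class.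

**Step 12**
Reactants: 18 3‑benzoyl vinylogous ester
Product: 19 (1S,5R,7S)‑3‑[(Z)‑hydroxy(phenyl)methylidene]‑8,8‑dimethyl‑1,5,7‑tris(3‑methylbut‑2‑en‑1‑yl)bicyclo[3.3.1]nonane‑2,4,9‑trione
Conditions: LiCl, DMSO, 120 °C; dilute HCl
Reagents that add atoms: none
Why: Nucleophilic demethylation: chloride attacks the O‑methyl group of the doubly activated enol ether (SN2) and releases the triketone as its lithium enolate, which gives the enol on acidification; no acid strong enough to touch the prenyl groups is used and no stereocentre is affected.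

## Compound list

1 | 3,3‑dimethylglutaric anhydride | CC1(C)CC(=O)OC(=O)C1 | starting material
2 | 5‑methoxy‑3,3‑dimethyl‑5‑oxopentanoic acid | COC(=O)CC(C)(C)CC(=O)O | intermediate
3 | prenyl bromide (1‑bromo‑3‑methylbut‑2‑ene) | CC(C)=CCBr | starting material
4 | rac‑4‑(methoxycarbonyl)‑3,3,7‑trimethyloct‑6‑enoic acid | COC(=O)C(CC=C(C)C)C(C)(C)CC(=O)O | intermediate
5 | (R)‑4‑benzyl‑1,3‑oxazolidin‑2‑one | O=C1N[C@H](Cc2ccccc2)CO1 | starting material
6 | mixed anhydride of 4 with pivalic acid | COC(=O)C(CC=C(C)C)C(C)(C)CC(=O)OC(=O)C(C)(C)C | intermediate (not isolated)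
7 | methyl 5‑[(4R)‑4‑benzyl‑2‑oxo‑1,3‑oxazolidin‑3‑yl]‑3,3‑dimethyl‑2‑(3‑methylbut‑2‑en‑1‑yl)‑5‑oxopentanoate, both C2 epimers | COC(=O)C(CC=C(C)C)C(C)(C)CC(=O)N1[C@H](Cc2ccccc2)COC1=O | intermediate
8 | methyl (4R)‑5‑[(4R)‑4‑benzyl‑2‑oxo‑1,3‑oxazolidin‑3‑yl]‑3,3‑dimethyl‑2,4‑bis(3‑methylbut‑2‑en‑1‑yl)‑5‑oxopentanoate, both C2 epimers | COC(=O)C(CC=C(C)C)C(C)(C)[C@@H](CC=C(C)C)C(=O)N1[C@H](Cc2ccccc2)COC1=O | intermediate
9 | methyl (4R)‑4‑(hydroxymethyl)‑3,3,7‑trimethyl‑2‑(3‑methylbut‑2‑en‑1‑yl)oct‑6‑enoate, both C2 epimers | COC(=O)C(CC=C(C)C)C(C)(C)[C@@H](CC=C(C)C)CO | intermediate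
10 | methyl (4R)‑4‑(iodomethyl)‑3,3,7‑trimethyl‑2‑(3‑methylbut‑2‑en‑1‑yl)oct‑6‑enoate, both C2 epimers | COC(=O)C(CC=C(C)C)C(C)(C)[C@@H](CC=C(C)C)CI | intermediate
11 | methyl acetoacetate | COC(=O)CC(C)=O | starting material
12 | dimethyl (4R)‑3,3‑dimethyl‑2,4‑bis(3‑methylbut‑2‑en‑1‑yl)‑7‑oxononanedioate, both C2 epimers | COC(=O)CC(=O)CC[C@H](CC=C(C)C)C(C)(C)C(CC=C(C)C)C(=O)OC | intermediate
13 | dimethyl (4S)‑3,3‑dimethyl‑2,4,6‑tris(3‑methylbut‑2‑en‑1‑yl)‑7‑oxononanedioate, C2 and C6 epimers | COC(=O)CC(=O)C(CC=C(C)C)C[C@H](CC=C(C)C)C(C)(C)C(CC=C(C)C)C(=O)OC | intermediate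
14 | dimethyl (2E,6S)‑3‑methoxy‑7,7‑dimethyl‑4,6,8‑tris(3‑methylbut‑2‑en‑1‑yl)non‑2‑enedioate, C4 and C8 epimers | COC(=O)/C=C(OC)\C(CC=C(C)C)C[C@H](CC=C(C)C)C(C)(C)C(CC=C(C)C)C(=O)OC | intermediate
15 | methyl (2E)‑3‑methoxy‑3‑[(1S,5S)‑4,4‑dimethyl‑1,3,5‑tris(3‑methylbut‑2‑en‑1‑yl)‑2‑oxocyclohexyl]prop‑2‑enoate, C3 of the ring epimeric | COC(=O)/C=C(OC)\[C@]1(CC=C(C)C)C[C@H](CC=C(C)C)C(C)(C)C(CC=C(C)C)C1=O | intermediate (not isolated)
16 | (1R,5S,7S)‑4‑methoxy‑8,8‑dimethyl‑1,5,7‑tris(3‑methylbut‑2‑en‑1‑yl)bicyclo[3.3.1]non‑3‑ene‑2,9‑dione | CC(C)=CC[C@H]1C[C@@]2(CC=C(C)C)C(OC)=CC(=O)[C@](CC=C(C)C)(C2=O)C1(C)C | intermediate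
17 | benzoyl chloride | O=C(Cl)c1ccccc1 | starting material
18 | (1S,5S,7S)‑3‑benzoyl‑4‑methoxy‑8,8‑dimethyl‑1,5,7‑tris(3‑methylbut‑2‑en‑1‑yl)bicyclo[3.3.1]non‑3‑ene‑2,9‑dione | CC(C)=CC[C@H]1C[C@@]2(CC=C(C)C)C(OC)=C(C(=O)c3ccccc3)C(=O)[C@](CC=C(C)C)(C2=O)C1(C)C | intermediate
19 | (1S,5R,7S)‑3‑[(Z)‑hydroxy(phenyl)methylidene]‑8,8‑dimethyl‑1,5,7‑tris(3‑methylbut‑2‑en‑1‑yl)bicyclo[3.3.1]nonane‑2,4,9‑trione | CC(C)=CC[C@H]1C[C@@]2(CC=C(C)C)C(=O)/C(=C(/O)c3ccccc3)C(=O)[C@](CC=C(C)C)(C2=O)C1(C)C | target

## Step count and least certain steps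

Total: 12 steps. Longest linear sequence: 12 steps (1 to 19); 3, 5, 11 and 17 are purchased.

**Step 10 (key step, proposed new method).**
- What may go wrong: the sequence may stop after the first closure because the enoate arm of 15 forms with C2 turned away from C5 and does not isomerise fast enough. Deprotonation may occur at C1 instead of C5 and be followed by conjugate addition–elimination at C4. Methoxide may cleave the non‑enolisable β‑dicarbonyl units (retro‑Claisen). The C1 enolate may acylate at oxygen. The facial preference at C5 may be weaker than the chair model predicts, since the C1 epimer with an axial prenyl fits that chair poorly.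
- Fallback (sets out from 13, returns at 16): the free β‑keto ester is used so that each closure is a known, anion‑driven condensation. LiN(iPr)2 (3 equiv, THF, −78 to 0 °C) forms the α,γ‑dianion of 13, whose γ‑carbon C5 acylates the C9 ester (γ‑acylation of a β‑keto ester dianion by an ester), giving methyl 3‑[(1S,5S)‑4,4‑dimethyl‑1,3,5‑tris(3‑methylbut‑2‑en‑1‑yl)‑2‑oxocyclohexyl]‑3‑oxopropanoate F1. Potassium tert‑butoxide in THF then closes ring A by Claisen condensation of the C1 enolate on the C2 ester. This is a classical Dieckmann‑type closure, because the product, (1R,5S,7S)‑8,8‑dimethyl‑1,5,7‑tris(3‑methylbut‑2‑en‑1‑yl)bicyclo[3.3.1]nonane‑2,4,9‑trione F2, is deprotonated at C3 as it forms, and the C3–C4 enolate bond rotates, so no alkene geometry has to be right. O‑Methylation of F2 with Me3SiCHN2 in MeOH/toluene gives 16 together with its regioisomer (1R,5S,7S)‑2‑methoxy‑8,8‑dimethyl‑1,5,7‑tris(3‑methylbut‑2‑en‑1‑yl)bicyclo[3.3.1]non‑2‑ene‑4,9‑dione F3, which is separated and returned to F2 with LiCl in DMSO.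

**Step 7.**
- What may go wrong: substitution at the β‑branched iodide is slow, so elimination to the 1,1‑disubstituted alkene, proton transfer from C1–H to the dianion, and closure of 10 to the δ‑lactone with loss of iodomethane can compete.
- Fallback (sets out from 9, returns at 12): C5–C6 is made as an alkene instead of by substitution. Oxidation of 9 with Dess–Martin periodinane (NaHCO3) gives methyl (4R)‑4‑formyl‑3,3,7‑trimethyl‑2‑(3‑methylbut‑2‑en‑1‑yl)oct‑6‑enoate F4. Horner–Wadsworth–Emmons reaction with the dianion (NaH, 2 equiv, THF) of methyl 4‑(diethoxyphosphoryl)‑3‑oxobutanoate gives dimethyl (4S,5E)‑3,3‑dimethyl‑2,4‑bis(3‑methylbut‑2‑en‑1‑yl)‑7‑oxonon‑5‑enedioate F5. Hydrogenation with RhCl(PPh3)3 and H2 in benzene, which saturates the disubstituted enone alkene and leaves the trisubstituted prenyl alkenes, gives 12.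

**Step 5.**
- What may go wrong: the δ‑hydroxy ester may lactonise during reduction or work‑up (gem‑dimethyl effect), the lactone or ester may be over‑reduced, and hydride may attack the ring carbonyl of the hindered imide.
- Fallback (sets out from 8, returns at 12): the alcohol oxidation level at C6 is avoided altogether. Lithium ethanethiolate (from EtSH and n‑butyllithium, THF, 0 °C) converts 8 into S‑ethyl thioester methyl (4R)‑4‑[(ethylsulfanyl)carbonyl]‑3,3,7‑trimethyl‑2‑(3‑methylbut‑2‑en‑1‑yl)oct‑6‑enoate F6. Fukuyama reduction (Et3SiH, Pd/C, acetone) gives the aldehyde F4, which is carried through the olefination and hydrogenation described under step 7 via the enone F5 to 12.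

**Step 4.**
- What may go wrong: alkylation of the congested enolate (α‑carbon next to the quaternary C8) may be incomplete, the sodium enolate may fragment to a ketene on warming, and facial selectivity may erode if the reaction has to be run warmer.
- Fallback (sets out from 7, returns at 8): the side chain is installed in two stages. Alkylation of the enolate of 7 with allyl iodide, a smaller and more reactive electrophile, gives methyl (4R)‑5‑[(4R)‑4‑benzyl‑2‑oxo‑1,3‑oxazolidin‑3‑yl]‑3,3‑dimethyl‑2‑(3‑methylbut‑2‑en‑1‑yl)‑5‑oxo‑4‑(prop‑2‑en‑1‑yl)pentanoate F7. Cross‑metathesis with 2‑methylbut‑2‑ene and the second‑generation Grubbs catalyst (CH2Cl2, 40 °C) converts the allyl group into prenyl and gives 8; the existing prenyl group is a trisubstituted alkene and reacts at most degenerately.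

**Step 9.**
- What may go wrong: acid may add methanol to the prenyl double bonds or cyclise the enol onto the C5 prenyl group, and ketalisation at the α‑branched ketone may be slow.
- Fallback (sets out from 13, returns at 14): a base‑only route. Enol tosylation of 13 (TsCl, N‑methylimidazole, Et3N, MeCN) gives dimethyl (6S)‑7,7‑dimethyl‑4,6,8‑tris(3‑methylbut‑2‑en‑1‑yl)‑3‑(tosyloxy)non‑2‑enedioate F8 (either alkene isomer). Addition–elimination with NaOMe in MeOH replaces tosylate by methoxide under equilibrating conditions and gives 14.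

## Further compounds

F1 | step 10 | methyl 3‑[(1S,5S)‑4,4‑dimethyl‑1,3,5‑tris(3‑methylbut‑2‑en‑1‑yl)‑2‑oxocyclohexyl]‑3‑oxopropanoate | COC(=O)CC(=O)[C@]1(CC=C(C)C)C[C@H](CC=C(C)C)C(C)(C)C(CC=C(C)C)C1=O
F2 | step 10 | (1R,5S,7S)‑8,8‑dimethyl‑1,5,7‑tris(3‑methylbut‑2‑en‑1‑yl)bicyclo[3.3.1]nonane‑2,4,9‑trione | CC(C)=CC[C@H]1C[C@@]2(CC=C(C)C)C(=O)CC(=O)[C@](CC=C(C)C)(C2=O)C1(C)C
F3 | step 10 | (1R,5S,7S)‑2‑methoxy‑8,8‑dimethyl‑1,5,7‑tris(3‑methylbut‑2‑en‑1‑yl)bicyclo[3.3.1]non‑2‑ene‑4,9‑dione | CC(C)=CC[C@H]1C[C@@]2(CC=C(C)C)C(=O)C=C(OC)[C@](CC=C(C)C)(C2=O)C1(C)C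
F4 | step 7 | methyl (4R)‑4‑formyl‑3,3,7‑trimethyl‑2‑(3‑methylbut‑2‑en‑1‑yl)oct‑6‑enoate | COC(=O)C(CC=C(C)C)C(C)(C)[C@@H](CC=C(C)C)C=O
F5 | step 7 | dimethyl (4S,5E)‑3,3‑dimethyl‑2,4‑bis(3‑methylbut‑2‑en‑1‑yl)‑7‑oxonon‑5‑enedioate | COC(=O)CC(=O)/C=C/[C@H](CC=C(C)C)C(C)(C)C(CC=C(C)C)C(=O)OC
F6 | step 5 | methyl (4R)‑4‑[(ethylsulfanyl)carbonyl]‑3,3,7‑trimethyl‑2‑(3‑methylbut‑2‑en‑1‑yl)oct‑6‑enoate | COC(=O)C(CC=C(C)C)C(C)(C)[C@@H](CC=C(C)C)C(=O)SCC
F7 | step 4 | methyl (4R)‑5‑[(4R)‑4‑benzyl‑2‑oxo‑1,3‑oxazolidin‑3‑yl]‑3,3‑dimethyl‑2‑(3‑methylbut‑2‑en‑1‑yl)‑5‑oxo‑4‑(prop‑2‑en‑1‑yl)pentanoate | COC(=O)C(CC=C(C)C)C(C)(C)[C@@H](CC=C)C(=O)N1[C@H](Cc2ccccc2)COC1=O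
F8 | step 9 | dimethyl (6S)‑7,7‑dimethyl‑4,6,8‑tris(3‑methylbut‑2‑en‑1‑yl)‑3‑(tosyloxy)non‑2‑enedioate | COC(=O)C=C(OS(=O)(=O)c1ccc(C)cc1)C(CC=C(C)C)C[C@H](CC=C(C)C)C(C)(C)C(CC=C(C)C)C(=O)OC
A1 | alternative 1 | 3‑[(1S)‑2,2‑dimethyl‑4‑(triisopropylsilyloxy)cyclohex‑3‑ene‑1‑carbonyl]‑1,3‑oxazolidin‑2‑one | O=C1OCCN1C(=O)[C@H]1CCC(O[Si](C(C)C)(C(C)C)C(C)C)=CC1(C)C
A2 | alternative 1 | 4‑methyl‑2‑(triisopropylsilyloxy)penta‑1,3‑diene | C=C(O[Si](C(C)C)(C(C)C)C(C)C)C=C(C)C
A3 | alternative 1 | 3‑acryloyl‑1,3‑oxazolidin‑2‑one | C=CC(=O)N1CCOC1=O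
A4 | alternative 2 | (1S,5R)‑3‑[(Z)‑hydroxy(phenyl)methylidene]‑8,8‑dimethyl‑1,5‑bis(3‑methylbut‑2‑en‑1‑yl)bicyclo[3.3.1]nonane‑2,4,7,9‑tetrone | O=C1C[C@@]2(CC=C(C)C)C(=O)/C(=C(/O)c3ccccc3)C(=O)[C@](CC=C(C)C)(C2=O)C1(C)C
A5 | alternative 2 | (6S)‑2‑[hydroxy(phenyl)methylidene]‑6‑(2‑methyl‑3‑oxobutan‑2‑yl)‑4,6‑bis(3‑methylbut‑2‑en‑1‑yl)cyclohexane‑1,3,5‑trione | CC(=O)C(C)(C)[C@@]1(CC=C(C)C)C(=O)C(CC=C(C)C)C(=O)C(=C(O)c2ccccc2)C1=O
A6 | alternative 3 | (1R,5S,7S)‑2‑methoxy‑8,8‑dimethyl‑5,7‑bis(3‑methylbut‑2‑en‑1‑yl)bicyclo[3.3.1]non‑2‑ene‑4,9‑dione | CC(C)=CC[C@H]1C[C@@]2(CC=C(C)C)C(=O)C=C(OC)[C@H](C2=O)C1(C)C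
A7 | alternative 3 | cis‑fused 7a‑hydroxy‑6‑methoxy‑1,1‑dimethyl‑2,3a‑bis(3‑methylbut‑2‑en‑1‑yl)‑1,2,3,3a,7,7a‑hexahydro‑4H‑inden‑4‑one | CC(C)=CC[C@H]1C[C@@]2(CC=C(C)C)C(=O)C=C(OC)C[C@@]2(O)C1(C)C
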